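Stipulin is cut at its two aryl–CH2 bonds, at C5' of ring A and C3 of ring B. Each of these carbons lies ortho to a phenol oxygen (O4' and O4) and can be bought as a C–Br carbon, so the chalcone is built first with bromine marking both sites. One twofold Stille coupling with a prenylstannane then installs both prenyl groups and completes the carbon skeleton without touching C3'. Its substrate is the E-configured 3,5'-dibromo-2',4',4-trihydroxychalcone with O4 and O4' masked as acetates and the hydrogen-bonded 2'-OH left free. The feature exploited is thus the pair of ortho-oxygenated ring carbons C5' and C3, addressed as aryl bromides. Methanolysis of the acetates then gives the target.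

Key step: step 3

Remark: ring A is the ketone-derived ring (primed locants) and ring B the aldehyde-derived ring; compounds 1, 2 and 6 are taken as purchased, and the only stereo-element of the target is the E double bond.

Step 1
Reactants: 1 1-(5-bromo-2,4-dihydroxyphenyl)ethanone; 2 3-bromo-4-hydroxybenzaldehyde
Product: 4 (E)-3-(3-bromo-4-hydroxyphenyl)-1-(5-bromo-2,4-dihydroxyphenyl)prop-2-en-1-one, via racemic aldol adduct 3 (not isolated)
Conditions: dry HCl (saturated in EtOH), 0 °C → rt
Reagents that add atoms: none
Why: Acid-catalysed Claisen–Schmidt (crossed aldol) condensation, in which the enol of the methyl ketone adds to the protonated aldehyde and the benzylic aldol 3 loses water to the conjugated, thermodynamically preferred E-enone; acid avoids the phenoxide formation that would deactivate both unprotected partners under base and is harmless at this stage because no prenyl group is present yet.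

Step 2
Reactants: 4 (E)-3-(3-bromo-4-hydroxyphenyl)-1-(5-bromo-2,4-dihydroxyphenyl)prop-2-en-1-one
Product: 5 (E)-3-(4-acetoxy-3-bromophenyl)-1-(4-acetoxy-5-bromo-2-hydroxyphenyl)prop-2-en-1-one
Conditions: Ac2O (2.2 equiv), pyridine/CH2Cl2, 0 °C
Reagents that add atoms: acetic anhydride, CC(=O)OC(C)=O
Why: Pyridine-mediated O-acetylation of phenols, selective because the 4- and 4'-hydroxyls are free nucleophiles whereas the 2'-hydroxyl is held in a strong intramolecular hydrogen bond to the ketone and should stay untouched with a slight excess of anhydride at low temperature.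

Step 3
Reactants: 5 (E)-3-(4-acetoxy-3-bromophenyl)-1-(4-acetoxy-5-bromo-2-hydroxyphenyl)prop-2-en-1-one; 6 tributyl(3-methylbut-2-enyl)stannane (2.6 equiv)
Product: 7 stipulin 4,4'-diacetate, (E)-3-[4-acetoxy-3-(3-methylbut-2-enyl)phenyl]-1-[4-acetoxy-2-hydroxy-5-(3-methylbut-2-enyl)phenyl]prop-2-en-1-one
Conditions: Pd(PPh3)4 (10 mol %), DMF (degassed, amine-free), 90 °C, argon
Reagents that add atoms: none
Why: Oxidative addition of zerovalent palladium at C5'–Br and C3–Br is followed by tin-to-palladium transfer of the prenyl group and by reductive elimination from the aryl(prenyl) complex of divalent palladium, which forms each aryl–CH2 bond; the closest known reaction type is the Migita–Kosugi–Stille coupling of aryl bromides with allylic stannanes. No ring is closed and no stereocenter is created, and the E-enone is a spectator that is already the thermodynamic isomer. The selectivity needed is linear over branched prenyl transfer at both sites: the prenyl ligand equilibrates between its sigma and pi forms and, with PPh3 on the metal, should couple at the unhindered CH2 end and not at the CMe2 end. Site selectivity is settled by the substrate, since bromine already sits at C5' and C3 and C3' carries only hydrogen. The acetates on O4 and O4' lower the electron density of both bromoarenes for faster oxidative addition and keep these oxygens from adding to the new prenyl groups, while the neutral, base-free medium should leave the chelated 2'-OH alone and give no flavanone; amine-free DMF guards the aryl acetates against aminolysis.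

Step 4
Reactants: 7 stipulin 4,4'-diacetate
Product: 8 stipulin, (E)-1-[2,4-dihydroxy-5-(3-methylbut-2-enyl)phenyl]-3-[4-hydroxy-3-(3-methylbut-2-enyl)phenyl]prop-2-en-1-one
Conditions: K2CO3 (0.3 equiv), MeOH (degassed), 0 °C → rt; aq. NH4Cl quench
Reagents that add atoms: none
Why: Base-catalysed transesterification (Zemplén-type methanolysis) of two aryl acetates, which are activated esters and should cleave quickly under cold, weakly basic conditions that leave the prenyl groups untouched and give the 2'-hydroxychalcone little time for oxa-Michael closure to the flavanone.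

Compound list
1 | 1-(5-bromo-2,4-dihydroxyphenyl)ethanone | CC(=O)c1cc(Br)c(O)cc1O | starting material
2 | 3-bromo-4-hydroxybenzaldehyde | O=Cc1ccc(O)c(Br)c1 | starting material
3 | 3-(3-bromo-4-hydroxyphenyl)-1-(5-bromo-2,4-dihydroxyphenyl)-3-hydroxypropan-1-one (racemic aldol adduct, not isolated) | O=C(CC(O)c1ccc(O)c(Br)c1)c1cc(Br)c(O)cc1O | intermediate
4 | (E)-3-(3-bromo-4-hydroxyphenyl)-1-(5-bromo-2,4-dihydroxyphenyl)prop-2-en-1-one | O=C(/C=C/c1ccc(O)c(Br)c1)c1cc(Br)c(O)cc1O | intermediate
5 | (E)-3-(4-acetoxy-3-bromophenyl)-1-(4-acetoxy-5-bromo-2-hydroxyphenyl)prop-2-en-1-one | CC(=O)Oc1ccc(/C=C/C(=O)c2cc(Br)c(OC(C)=O)cc2O)cc1Br | intermediate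
6 | tributyl(3-methylbut-2-enyl)stannane | CC(C)=CC[Sn](CCCC)(CCCC)CCCC | starting material
7 | stipulin 4,4'-diacetate | CC(C)=CCc1cc(/C=C/C(=O)c2cc(CC=C(C)C)c(OC(C)=O)cc2O)ccc1OC(C)=O | intermediate
8 | stipulin | CC(C)=CCc1cc(/C=C/C(=O)c2cc(CC=C(C)C)c(O)cc2O)ccc1O | target

Total step count: 4. Longest linear sequence: 4 steps (1 and 2 → 4 → 5 → 7 → 8).

Steps most likely to fail

Step 3. The prenyl group may be delivered through its substituted end at one or both sites, giving reverse-prenylated material. The second coupling may also stall, or a C–Br bond may be reduced. The fallback sets out from 5 and comes back at 7. A twofold Stille coupling of 5 with allyltributylstannane (Pd(PPh3)4, DMF, 90 °C) has no linear/branched question because the allyl group is symmetrical. It should give (E)-3-(4-acetoxy-3-allylphenyl)-1-(4-acetoxy-5-allyl-2-hydroxyphenyl)prop-2-en-1-one F1. Olefin cross-metathesis of F1 with excess 2-methylbut-2-ene, using the second-generation Grubbs catalyst (H2IMes)(PCy3)Cl2Ru=CHPh in CH2Cl2 at 35 °C, should then turn both terminal allyl groups into prenyl groups. The conjugated, 1,2-disubstituted enone is too electron-poor to take part, so the product is 7.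

Step 1. The condensation of the unprotected polyphenols may stay incomplete. It may also be diverted by acid-promoted attack of the aldehyde on C3' of ring A or by closure of the 2'-hydroxychalcone to the flavanone. The fallback sets out from 1 and 2 and comes back at 4.
- Compound 1 with chloromethyl methyl ether (1.1 equiv) and K2CO3 in acetone should give 1-[5-bromo-2-hydroxy-4-(methoxymethoxy)phenyl]ethanone F2, since only the non-chelated hydroxyl reacts.
- Compound 2 under the same conditions should give 3-bromo-4-(methoxymethoxy)benzaldehyde F3.
- Base-mediated Claisen–Schmidt condensation of F2 with F3 (KOH, EtOH/H2O, rt) proceeds through the racemic aldol adduct 3-[3-bromo-4-(methoxymethoxy)phenyl]-1-[5-bromo-2-hydroxy-4-(methoxymethoxy)phenyl]-3-hydroxypropan-1-one F4, which is not isolated. It should give (E)-3-[3-bromo-4-(methoxymethoxy)phenyl]-1-[5-bromo-2-hydroxy-4-(methoxymethoxy)phenyl]prop-2-en-1-one F5.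
- Acetal cleavage of F5 with HCl in MeOH at 40 °C, done before any prenyl group is present, should release 4.

Step 4. Base may trigger oxa-Michael closure of the 2'-phenoxide onto the enone, and the electron-rich phenoxides may be oxidised by air during deacetylation. The fallback sets out from 4 and comes back at 8, replacing the acetates by silyl ethers that are removed without base.
- Compound 4 with tert-butyldimethylsilyl chloride (2.2 equiv) and imidazole in DMF at 0 °C should give (E)-1-[5-bromo-4-(tert-butyldimethylsilyloxy)-2-hydroxyphenyl]-3-[3-bromo-4-(tert-butyldimethylsilyloxy)phenyl]prop-2-en-1-one F6.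
- The same twofold Stille coupling of F6 with 6 (Pd(PPh3)4, DMF, 90 °C) should give stipulin 4,4'-bis(tert-butyldimethylsilyl) ether F7.
- Tetrabutylammonium fluoride buffered with acetic acid in THF at 0 °C should cleave both aryl silyl ethers of F7 under nearly neutral conditions and give 8.

Further compounds
F1 | step 3 | (E)-3-(4-acetoxy-3-allylphenyl)-1-(4-acetoxy-5-allyl-2-hydroxyphenyl)prop-2-en-1-one | C=CCc1cc(/C=C/C(=O)c2cc(CC=C)c(OC(C)=O)cc2O)ccc1OC(C)=O
F2 | step 1 | 1-[5-bromo-2-hydroxy-4-(methoxymethoxy)phenyl]ethanone | CC(=O)c1cc(Br)c(OCOC)cc1O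
F3 | step 1 | 3-bromo-4-(methoxymethoxy)benzaldehyde | COCOc1ccc(C=O)cc1Br
F4 | step 1 | 3-[3-bromo-4-(methoxymethoxy)phenyl]-1-[5-bromo-2-hydroxy-4-(methoxymethoxy)phenyl]-3-hydroxypropan-1-one (racemic, not isolated) | COCOc1ccc(C(O)CC(=O)c2cc(Br)c(OCOC)cc2O)cc1Br
F5 | step 1 | (E)-3-[3-bromo-4-(methoxymethoxy)phenyl]-1-[5-bromo-2-hydroxy-4-(methoxymethoxy)phenyl]prop-2-en-1-one | COCOc1ccc(/C=C/C(=O)c2cc(Br)c(OCOC)cc2O)cc1Br
F6 | step 4 | (E)-1-[5-bromo-4-(tert-butyldimethylsilyloxy)-2-hydroxyphenyl]-3-[3-bromo-4-(tert-butyldimethylsilyloxy)phenyl]prop-2-en-1-one | CC(C)(C)[Si](C)(C)Oc1ccc(/C=C/C(=O)c2cc(Br)c(O[Si](C)(C)C(C)(C)C)cc2O)cc1Br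
F7 | step 4 | stipulin 4,4'-bis(tert-butyldimethylsilyl) ether | CC(C)=CCc1cc(/C=C/C(=O)c2cc(CC=C(C)C)c(O[Si](C)(C)C(C)(C)C)cc2O)ccc1O[Si](C)(C)C(C)(C)C
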